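All runs are simulated with constants of no real substance; noise was put on by code.

**The books.** Each mole of substrate you charge stays on the books, as substrate, intermediate, target, isomer of the product or side product, and those entries must add up to the charge. Substrate is the limiting reagent here, since reagent stands at 1.80 equiv.

| setting | east | north-east | west | zeta | theta | epsilon | delta |
|---|---|---|---|---|---|---|---|
| substrate | 0.050 M | 0.050 M | 0.050 M | 0.050 M | 0.050 M | 0.050 M | 0.050 M (fed, over 16.0 h) |
| reagent | 1.8 equiv | 0.90 equiv | 1.4 equiv | 1.80 equiv | 1.80 equiv (fed, over 16.0 h) | 1.80 equiv | 1.80 equiv |
| remark | run made earlier | run made earlier | run made earlier | everything together in a closed stirred flask, run for 20 h | a stirred flask in which reagent is dosed at a steady rate over 16.0 h without added volume, worked up at 20 h | a single well-mixed tank run continuously and read at steady state, 20 h in it on average | a stirred flask in which substrate is dosed at a steady rate over 16.0 h without added volume, worked up at 20 h |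
| time |  |  |  | 20 h | 20 h |  | 20 h |

- east (time / h: target / %): 2.00: 7.5; 5.00: 20.7; 10.0: 36.7; 15.0: 44.9; 20.0: 49.0
- north-east (time / h: target / %): 4.00: 9.7; 8.00: 18.3; 12.0: 24.9; 15.0: 27.6; 20.0: 32.0
- west (time / h: target / %): 4.00: 13.7; 8.00: 25.3; 12.0: 34.0; 15.0: 38.2; 20.0: 43.4

(scatter of a reading: 0.5 percentage points)

- the stated concentrations are those of everything mixed, before any reaction; amounts are the same in each set-up
- candidate steps: substrate + reagent -> intermediate + by-product; intermediate <-> isomer of the product; target + by-product -> side product; intermediate <-> target
- the feed brings no volume worth counting
- the earlier runs were made in a closed, stirred flask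

- the set-up with the highest amount of target at the outlet or at the end, in percent of the substrate put in ("none" if the first two lie within 2 percentage points) (zeta / theta / epsilon / delta / none)
- amount of target at the outlet or at the end, in percent of the substrate put in, zeta
- amount of target at the outlet or at the end, in percent of the substrate put in, theta
- amount of target at the outlet or at the end, in percent of the substrate put in, epsilon
- amount of target at the outlet or at the end, in percent of the substrate put in, delta

**Charge half-life.** At 4.00 h, the west and north-east runs gave target in the ratio 1.41 for reagent in the ratio 1.56, so the rate roughly follows reagent. Scale the north-east reading up to 1.80 equiv and you get 14.3 h. That is the charge half-life: the time substrate takes to halve with reagent held as charged, read from target and so rough.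

**Zeta's ledger.** Zeta repeats the east run, so enter 49.0% target. Its 20 h counts 1.40 half-lives, so enter about 37.9% substrate left. The difference, 13.1%, goes to intermediate, isomer and side product.

**Other set-ups.** A steady feed enters on average halfway through, so in theta and delta a portion gets 12.0 h, or 0.840 half-lives, fewer than zeta's. The east curve, read between its points at that time, gives about 40.0%, my figure for both. In epsilon, the same clock leaves 50.8% substrate at the outlet, more than zeta's. So I put zeta first.

**The forecast.** It says “Zeta simply repeats the east run” and names zeta as best: zeta 49%, theta 39%, epsilon 35.5%, delta 38.5%. My dosed figure stands above its theta value.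

**The flask.** Zeta gives 48.9%, theta 39.4%, epsilon 34.7% and delta 38.6%, so zeta is best.

    substrate + reagent → intermediate + by-product (k = 0.964 M⁻¹ h⁻¹)
    intermediate ⇌ isomer of the product (K = 2.10, k = 0.220 h⁻¹)
    target + by-product → side product (k = 0.520 M⁻¹ h⁻¹)
    intermediate ⇌ target (K = 13.7, k = 0.947 h⁻¹)

**Count applied.** At 20.0 h, zeta held 27.7% substrate, less than the counted 37.9%, and its other entries came to 23.4% against my 13.1%. Zeta leads theta by 9.5 percentage points. My 14.3 h was too long: the first step alone, with reagent as charged, has a half-life of 8.0 h in zeta. A neighbour of zeta charged at 0.20 M, same equivalents, has that half-life cut to 2.00 h, so its 20 h counts 10.0 and, with reagent held as charged, leaves 0.0977%. That neighbour held more substrate than this count, 2.09%, with 45.6% of its reagent left and 48.6% side product, and its target, 35.7%, stood below theta's 39.4%.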